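## Structural features

Ageconyflavone C is a flavone in which a benzene ring (ring A) is fused through the C4a–C8a bond to a 4-pyranone (ring C, made up of O1, C2, C3, C4, C4a and C8a), and an aryl ring (ring B) is attached by the C2–C1' bond. The molecule is flat and has no stereocentre. Ring A carries three contiguous methoxy groups at C5, C6 and C7 and a single hydrogen at C8. Ring B is a syringyl unit with methoxy groups at C3' and C5' and the only free hydroxyl at C4'. The fragile points are the electron-rich 4'-phenol (conjugated through ring B to C2 and easily oxidised), the 5-methoxy group peri to the C4 carbonyl (the first ether lost to Lewis acids), and C2 of the pyranone (opened by hot alkali). The real difficulty is regiochemical, because ring A must be 5,6,7-trioxygenated with C8 free and not the isomeric 5,7,8 pattern, and one of six oxygens must stay unmethylated. The key step exploits the O1–C8a bond: C8a is ortho to C4a, which carries the C4 carbonyl, and para to C6, so that in an open 2,3,4-trimethoxybenzoyl precursor it is the only C–H carbon ortho to the acyl group and a site of positive charge in the ring A radical cation.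

## Logic of the disconnections

10 to 9: the only change is the acyl group on the 4'-oxygen, so the bond cut in the forward sense is the aryl O–C(=O) bond. A free phenol would be the first site oxidised in the ring-closing step; as an ester the strongest donor of ring B becomes a weak one. Nothing is gained in skeleton, but the key step becomes possible. The forward step must cleave a hindered ester without opening the pyranone or touching five methyl ethers.

9 to 8: the O1–C8a bond is cut, opening ring C to a 1,3-diaryl-1,3-diketone. Cutting here removes any need for an oxygen or a halogen at the ring A ortho carbon, which ordinary electrophilic chemistry would not place there. The tricyclic target collapses to two aryl carbonyl halves joined by one methylene. The forward step must take two electrons and two protons from 8 selectively: at ring A not ring B, at the C–H ortho carbon not the methoxy-bearing one, and through oxygen.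

8 to 5 and 6 (through 7): the bond between the central methylene (future C3) and the ring B carbonyl (future C2) is cut. This is the Claisen-type polarity of a 1,3-diketone and leads to a methyl ketone and an aroyl chloride, each carrying one complete aryl ring. The forward step must acylate on carbon once only, and must not transfer the pivaloyl group of 5.

5 to 4: the C–Cl bond is exchanged for C–OH. The acid is the storable form; the chloride is made just before use. The forward step needs conditions neutral enough for the aryl ester.

4 to 1 and 2 (through 3): the aryl O–acyl bond is cut, giving the two commercial materials. The forward step must acylate a phenol flanked by two methoxy groups in the presence of a free carboxyl group and then return the carboxyl group unprotected.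

## Other disconnections considered

Alternative 1: Ring A is cut at C4a–C8a and ring C at O1–C2, leading to the open-chain tetraketo ester A1. In the forward sense A1, held as a magnesium polyenolate, would undergo an intramolecular Claisen condensation (C4a onto the ester carbon) to build ring A. Acid would then close O1–C2 to give A2.
- In favour: both rings arise from one acyclic chain, no aromatic ring A building block is needed, and the 6-methoxy group is placed by the chain. Each bond-forming event is a familiar condensation, so on precedent of reaction type it is the better of the two plans.
- Against: A1 is a sensitive polycarbonyl chain that needs several polyanion condensations to assemble, and it can fold in more than one way. After aromatisation two hydroxyls flank the acyl group, so closure through the other one would lead to the 8-methoxy isomer A3, and acid can interconvert such isomers. The chosen plan has no such ambiguity because ring A is bought with its three methoxy groups in place.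
- After the key step: A2 still needs two O-methylations (the chelated 5-hydroxyl being reluctant) and a debenzylation.
- Comparison: on structure, both plans are free of stereochemical issues, but the alternative leaves the ring A pattern open to isomerism where the chosen plan fixes it. On mechanism the alternative is the more conventional. On step economy it is clearly longer than five steps.

Alternative 2: Ring A is cut at C4a–C5, leading to the cyclobutenone A4, in which a four-membered ring is attached to C2 of a 6-aryl-4-pyranone. Heating A4 should open the cyclobutenone to a vinylketene. Its ketene carbon would bond to the neighbouring pyranone C–H carbon in a six-electron electrocyclisation, and tautomerisation would give the C5 phenol A5.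
- In favour: every ring A substituent comes from a defined cyclobutenone carbon, so the regiochemistry is unambiguous. The step is thermal and needs no oxidant or redox control. On both points it is better than the chosen plan.
- Against: A4 needs a multi-step assembly (a four-membered-ring building block cross-coupled to a preformed, functionalised pyranone). Its C4 hydrogen, acidic between a carbonyl and a heteroaryl ring, invites isomerisation before ring opening.
- After the key step: A5 needs methylation of the chelated 5-hydroxyl and then debenzylation.
- Comparison: the alternative is mechanistically safer at the key step and structurally less accessible before it. Its longest linear sequence would be well above five steps.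

Alternative 3: Ring C is cut at C4a–C4, C4–C3 and O1–C2, leading to the iodophenol A6, carbon monoxide and the aryl alkyne A7. With PdCl2(PPh3)2 and a secondary amine, a carbonylative Sonogashira coupling followed by 6-endo closure of the phenol onto the ynone should give A8.
- In favour: three bonds form in one operation from two small partners, and the reaction class is well established for flavones. A6 is one iodination away from a symmetrical phenol and A7 two steps from a commercial aldehyde. On precedent and convergence this is the stronger plan. On step count it is equal or slightly better (about five operations, longest linear sequence four).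
- Against: it needs toxic carbon monoxide and a palladium catalyst. The iodide of A6 is flanked by two oxygen substituents on an electron-rich ring, so oxidative addition would be slow. Direct coupling without CO uptake and 5-exo closure both compete with the wanted pathway. The benzyl ether must finally be removed without reducing C2=C3, and without a Lewis acid that would take the 5-methyl group.
- Comparison: the chosen plan needs no halogen on ring A, no metal catalyst and no gas, and ends with a gentler deprotection. Its weakness is that all its risk sits in one unprecedented step, which is why a conventional fallback from the same acid chloride is kept in reserve.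

Key step: step 4

Remark: closure at the only unsubstituted carbon ortho to the acyl group of a 2,3,4-trimethoxybenzoyl unit maps onto the 5,6,7-trimethoxy pattern with C8–H, so the structures of 8 and 9 are used unchanged. C8a is "ortho to the carbonyl" in the sense of being ortho to C4a, which bears it.

Remark: the ring B mask is kept as a pivalate. It is an electron-poor acyloxy group, too hindered to act as an acyl donor toward the enolate, and removable by methanolysis. Compound 8 is electrolysed as its neutral enol without added base, so that ring A, and not a diketonate, is the electron source.

## Route

Step 1
Reactants: 1 syringic acid; 2 pivaloyl chloride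
Product: 4 3,5-dimethoxy-4-(pivaloyloxy)benzoic acid, via mixed pivalic anhydride 3 (not isolated)
Conditions: 1 added slowly to PivCl (2.5 equiv), Et3N (3.5 equiv), DMAP (0.1 equiv), CH2Cl2, 0 °C to rt; then H2O/THF, rt; dil. HCl work-up
Reagents that add atoms: pivaloyl chloride (compound 2), CC(C)(C)C(=O)Cl; water, O
Why: DMAP-catalysed acylation of the phenol and of the carboxylate by the acid chloride, run with the acyl chloride in excess so that the phenol is pivaloylated before it can be aroylated by the mixed anhydride; the mixed anhydride 3 should then be hydrolysed in the aqueous quench at its unhindered aroyl carbonyl, while the shielded aryl pivalate survives.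

Step 2
Reactants: 4 3,5-dimethoxy-4-(pivaloyloxy)benzoic acid
Product: 5 3,5-dimethoxy-4-(pivaloyloxy)benzoyl chloride
Conditions: (COCl)2 (1.5 equiv), DMF (cat.), CH2Cl2, 0 °C to rt; evaporate, use at once
Reagents that add atoms: oxalyl chloride, ClC(=O)C(=O)Cl
Why: Acid chloride formation through the Vilsmeier-type chloroiminium species from DMF and oxalyl chloride; the conditions are neutral and mild, so the aryl ester and the methyl ethers should not be affected.

Step 3
Reactants: 6 2,3,4-trimethoxyacetophenone; 5 3,5-dimethoxy-4-(pivaloyloxy)benzoyl chloride
Product: 8 2,6-dimethoxy-4-[3-oxo-3-(2,3,4-trimethoxyphenyl)propanoyl]phenyl pivalate, via bromomagnesium enolate 7 (not isolated)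
Conditions: 6 (1.2 equiv), 5, MgBr2·OEt2 (2.5 equiv), CH2Cl2, then i-Pr2NEt (3 equiv), 0 °C to rt; 1 M HCl work-up
Reagents that add atoms: none
Why: Crossed Claisen-type C-acylation under soft enolisation: MgBr2 bound to the ketone makes the methyl protons acidic enough for the amine, the enolate 7 is acylated on carbon by 5, and the product is held as a magnesium diketonate chelate that resists a second acylation; the hindered pivalate is not an acyl donor here.

Step 4
Reactants: 8 2,6-dimethoxy-4-[3-oxo-3-(2,3,4-trimethoxyphenyl)propanoyl]phenyl pivalate
Product: 9 2,6-dimethoxy-4-(5,6,7-trimethoxy-4-oxo-4H-chromen-2-yl)phenyl pivalate (4'-O-pivaloyl Ageconyflavone C)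
Conditions: undivided cell, graphite anode, Pt cathode, Bu4NPF6 (0.1 M), HFIP/CH2Cl2 (9:1), 5 mM in 8, controlled potential at the first anodic wave (Ag/AgCl reference), 2.0–2.2 F/mol, rt, no added base
Reagents that add atoms: none
Why: Proposed new method: ring A of the neutral enol of 8 is the most electron-rich π system and should lose one electron at the carbon anode to a radical cation that hexafluoroisopropanol stabilises without trapping it; the positive charge sits largely on the methoxy-bearing carbons and on the C–H carbon para to the central methoxy group, which is the free carbon ortho to the acyl group. After rotation about the bond between the ring A carbonyl and the central CH, the enol oxygen on the ring B side reaches that carbon and adds to it, a six-membered closure of an oxygen nucleophile onto an arene sp2 carbon (6-endo with respect to the C4a–C8a bond; ring C is the only ring formed); proton loss, a second and easier one-electron oxidation of the cyclohexadienyl radical, and loss of the C8a proton restore aromaticity, while the cathode turns the released protons into H2, so no chemical oxidant is consumed. The closest known reaction types are the anodic dehydrogenative lactonisation of 2-arylbenzoic acids and the anodic C–H etherification of electron-rich arenes in fluorinated alcohols; new here are the enol oxygen as nucleophile and the 4-pyranone as the ring formed. No stereocentre is created. Three selectivities are needed: ring A over ring B, secured by three methoxy donors against two methoxy groups plus an electron-poor pivaloyloxy group and by electrolysis at the first wave; the C–H carbon over the methoxy-bearing ortho carbon, secured because only the adduct at the C–H carbon is drained irreversibly by the second electron transfer and proton loss; and oxygen over carbon reactivity of the dicarbonyl unit, secured by geometry (closure through C3 would need a four-membered ring) and by dilution against intermolecular coupling. Leaving out base keeps the diketone out of its enolate, whose radical would prefer the more nucleophilic ortho carbons of ring B, and keeps hexafluoroisopropoxide from competing as a nucleophile.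

Step 5
Reactants: 9 2,6-dimethoxy-4-(5,6,7-trimethoxy-4-oxo-4H-chromen-2-yl)phenyl pivalate
Product: 10 Ageconyflavone C, 2-(4-hydroxy-3,5-dimethoxyphenyl)-5,6,7-trimethoxy-4H-chromen-4-one
Conditions: K2CO3 (2 equiv), MeOH/THF, rt; aq. NH4Cl then dil. HCl to pH 5
Reagents that add atoms: none
Why: Base-mediated transesterification (methanolysis): methoxide attacks the ester carbonyl and a phenoxide stabilised through ring B and the chromone leaves; methyl ethers and the pyranone should be inert to carbonate in methanol at room temperature.

## Compound list

1 | syringic acid (4-hydroxy-3,5-dimethoxybenzoic acid) | COc1cc(C(=O)O)cc(OC)c1O | starting material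
2 | pivaloyl chloride | CC(C)(C)C(=O)Cl | starting material
3 | 3,5-dimethoxy-4-(pivaloyloxy)benzoic pivalic anhydride | COc1cc(C(=O)OC(=O)C(C)(C)C)cc(OC)c1OC(=O)C(C)(C)C | intermediate
4 | 3,5-dimethoxy-4-(pivaloyloxy)benzoic acid | COc1cc(C(=O)O)cc(OC)c1OC(=O)C(C)(C)C | intermediate
5 | 3,5-dimethoxy-4-(pivaloyloxy)benzoyl chloride | COc1cc(C(=O)Cl)cc(OC)c1OC(=O)C(C)(C)C | intermediate
6 | 2,3,4-trimethoxyacetophenone | CC(=O)c1ccc(OC)c(OC)c1OC | starting material
7 | bromomagnesium enolate of 2,3,4-trimethoxyacetophenone | C=C(O[Mg]Br)c1ccc(OC)c(OC)c1OC | intermediate
8 | 2,6-dimethoxy-4-[3-oxo-3-(2,3,4-trimethoxyphenyl)propanoyl]phenyl pivalate (drawn as the diketo form) | COc1ccc(C(=O)CC(=O)c2cc(OC)c(OC(=O)C(C)(C)C)c(OC)c2)c(OC)c1OC | intermediate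
9 | 2,6-dimethoxy-4-(5,6,7-trimethoxy-4-oxo-4H-chromen-2-yl)phenyl pivalate | COc1cc(-c2cc(=O)c3c(OC)c(OC)c(OC)cc3o2)cc(OC)c1OC(=O)C(C)(C)C | intermediate
10 | Ageconyflavone C | COc1cc(-c2cc(=O)c3c(OC)c(OC)c(OC)cc3o2)cc(OC)c1O | target

## Step count and risk

Total step count: 5. Longest linear sequence: 5 (1 to 4 to 5 to 8 to 9 to 10); compound 6 enters at step 3.

**Step 4 (key step, proposed new method).**
- What may go wrong: electron loss and ring closure at the wrong site. The free ortho carbons of ring B are ortho and para to methoxy groups, so selectivity between the rings rests only on a modest difference in oxidation potential. The central methoxy group of ring A is twisted out of the ring plane by its neighbours, which weakens the para activation the closure relies on. Other risks are ipso substitution at the methoxy-bearing ortho carbon with loss of methanol, further oxidation of the product (its ring A carries four oxygen substituents), and intermolecular coupling through the central carbon of the dicarbonyl unit.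
- Fallback (known chemistry, setting out from 5 and returning to the route at 9): commercially available 1-(6-hydroxy-2,3,4-trimethoxyphenyl)ethanone F1 is converted to its lithium dianion (LiN(SiMe3)2, 3.2 equiv, THF, −78 °C). The dianion of F1 is C-acylated with 5 to give 4-[3-(6-hydroxy-2,3,4-trimethoxyphenyl)-3-oxopropanoyl]-2,6-dimethoxyphenyl pivalate F2. Warming F2 in AcOH with catalytic H2SO4 should bring about cyclodehydration through the free ortho hydroxyl and give 9, where the route resumes at step 5. The ring A oxygen is then bought with F1 rather than made.

**Step 3.**
- What may go wrong: acylation on oxygen or a second acylation instead of a single C-acylation; magnesium-assisted loss of the methyl group ortho to the ketone; transfer of the pivaloyl group to the enolate. The hindered, chelating ortho-methoxy ketone may enolise slowly.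
- Fallback (setting out from 6 and 2 and returning to the route at 8): commercially available 4-hydroxy-3,5-dimethoxybenzaldehyde F3 (syringaldehyde) is pivaloylated with 2 (Et3N, DMAP, CH2Cl2), which converts F3 into 4-formyl-2,6-dimethoxyphenyl pivalate F4. The lithium enolate of 6 (LiN(i-Pr)2, THF, −78 °C) is added to F4 to give the racemic aldol 4-[1-hydroxy-3-oxo-3-(2,3,4-trimethoxyphenyl)propyl]-2,6-dimethoxyphenyl pivalate F5. Oxidation of F5 with Dess–Martin periodinane (CH2Cl2, rt) should give 8. The C–C bond is then made by aldol addition instead of acylation, and the stereocentre of F5 disappears on oxidation.

**Step 5.**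
- What may go wrong: slow methanolysis of an ester shielded by a tert-butyl group and two ortho methoxy groups, and, if the reaction is forced, conjugate attack of alkoxide at C2 with opening of the pyranone.
- Fallback (setting out from 9 and returning to the route at 10): 9 is saponified with aqueous LiOH in THF/MeOH, accepting that hydroxide may also open ring C to 1-(6-hydroxy-2,3,4-trimethoxyphenyl)-3-(4-hydroxy-3,5-dimethoxyphenyl)propane-1,3-dione F6. The crude mixture is then warmed in AcOH with catalytic H2SO4, which should re-close F6 through its only free ortho hydroxyl and deliver 10. Ring opening is thereby turned from a loss into an intermediate.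

## Further compounds

F1 | step 4 | 1-(6-hydroxy-2,3,4-trimethoxyphenyl)ethanone | CC(=O)c1c(O)cc(OC)c(OC)c1OC
F2 | step 4 | 4-[3-(6-hydroxy-2,3,4-trimethoxyphenyl)-3-oxopropanoyl]-2,6-dimethoxyphenyl pivalate | COc1cc(O)c(C(=O)CC(=O)c2cc(OC)c(OC(=O)C(C)(C)C)c(OC)c2)c(OC)c1OC
F3 | step 3 | 4-hydroxy-3,5-dimethoxybenzaldehyde | COc1cc(C=O)cc(OC)c1O
F4 | step 3 | 4-formyl-2,6-dimethoxyphenyl pivalate | COc1cc(C=O)cc(OC)c1OC(=O)C(C)(C)C
F5 | step 3 | 4-[1-hydroxy-3-oxo-3-(2,3,4-trimethoxyphenyl)propyl]-2,6-dimethoxyphenyl pivalate (racemic) | COc1ccc(C(=O)CC(O)c2cc(OC)c(OC(=O)C(C)(C)C)c(OC)c2)c(OC)c1OC
F6 | step 5 | 1-(6-hydroxy-2,3,4-trimethoxyphenyl)-3-(4-hydroxy-3,5-dimethoxyphenyl)propane-1,3-dione | COc1cc(O)c(C(=O)CC(=O)c2cc(OC)c(O)c(OC)c2)c(OC)c1OC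
A1 | alternative 1 | methyl 9-[4-(benzyloxy)-3,5-dimethoxyphenyl]-4-methoxy-3,5,7,9-tetraoxononanoate (racemic, drawn as the keto form) | COC(=O)CC(=O)C(OC)C(=O)CC(=O)CC(=O)c1cc(OC)c(OCc2ccccc2)c(OC)c1
A2 | alternative 1 | 4'-benzyloxy-5,7-dihydroxy-6,3',5'-trimethoxyflavone | COc1cc(-c2cc(=O)c3c(O)c(OC)c(O)cc3o2)cc(OC)c1OCc1ccccc1
A3 | alternative 1 | 4'-benzyloxy-5,7-dihydroxy-8,3',5'-trimethoxyflavone | COc1cc(-c2cc(=O)c3c(O)cc(O)c(OC)c3o2)cc(OC)c1OCc1ccccc1
A4 | alternative 2 | 4-{6-[4-(benzyloxy)-3,5-dimethoxyphenyl]-4-oxo-4H-pyran-2-yl}-2,3-dimethoxycyclobut-2-en-1-one (racemic) | COC1=C(OC)C(c2cc(=O)cc(-c3cc(OC)c(OCc4ccccc4)c(OC)c3)o2)C1=O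
A5 | alternative 2 | 4'-benzyloxy-5-hydroxy-6,7,3',5'-tetramethoxyflavone | COc1cc2oc(-c3cc(OC)c(OCc4ccccc4)c(OC)c3)cc(=O)c2c(O)c1OC
A6 | alternative 3 | 2-iodo-3,4,5-trimethoxyphenol | COc1cc(O)c(I)c(OC)c1OC
A7 | alternative 3 | 2-(benzyloxy)-5-ethynyl-1,3-dimethoxybenzene | C#Cc1cc(OC)c(OCc2ccccc2)c(OC)c1
A8 | alternative 3 | 4'-O-benzyl Ageconyflavone C | COc1cc(-c2cc(=O)c3c(OC)c(OC)c(OC)cc3o2)cc(OC)c1OCc1ccccc1
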